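Start from 30.6%: that is the mean E of the oak readings from 8.00 min to 60.0 min, as a share of the D and Z together charged. Oak is the very flask you are asked about, and at 80 min you may act on it.

| flask | D | Z | temperature | remark | time |
|---|---|---|---|---|---|
| oak | 1 M | 0.25 M | 5 °C | the very flask that is asked about, followed so far |  |
| flask | 1.0 M | 0.250 M | 5 °C |  | 80 min |

- oak (time / min: E / %, D / %): 5.00: 34.4, 0; 8.00: 30.7, 0.3; 12.0: 30.7, 0; 20.0: 30.9, 0; 30.0: 31.1, 0.2; 40.0: 30.0, 0; 60.0: 30.5, 0.1

(readings scatter by 0.5 percentage points)

- dusk: at 80 min raise the temperature by 15 K, then wait 25 min
- summer: at 80 min add D, 50.0% of the amount charged, then wait 25 min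
- winter: at 80 min take out 90% of the E then present, then wait 25 min
- autumn: change nothing and wait 25 min more

- what is taken out of E is counted as made
- the earlier runs do not show what temperature does; that part of a forecast is a guess
- additions bring no volume worth counting

- E, in percent of the D and Z together first charged, at 80 min
- which option adds most E ("none" when 2 percentage points or less is all one gets) (dusk / summer / winter / autumn / none)
- E present, with what was taken out counted in, in percent of the D and Z together first charged, after dusk
- E present, with what was taken out counted in, in percent of the D and Z together first charged, after autumn

Build this flask up one process at a time. Take the main step first, D going one to one into E. The oak run reads D at 0% by 5.00 min, so E should stop at 80.0%, far above the plateau. Z is never read, so let it feed the same pool, which then holds the whole charge and widens the gap. Now add a loss: in oak E falls from 34.4% to 30.7% with D reading 0.3%. A one-way loss should carry E on down, yet the oak readings stay flat within their scatter for 52.0 min. So I add the way back: E exchanges with a hidden partner, and what I take as constant is a ratio, not an amount.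

Freeze it. The hold ratio, the part of the charge that is not E divided by E (an apparent equilibrium constant), reads 2.26 in oak. Oak levelled off by 8.00 min, well inside the 25 min of waiting, so by my reckoning a pool disturbed at 5 °C rebalances in time. Autumn then adds nothing, and 80 min reads 30.6%. Summer puts fresh material into the pool and E takes its share, a gain of 12 percentage points. Winter removes 90% of E, and the rest rebalances, a gain of 19 points, more than summer, for a total of 49.8%. Dusk changes the ratio itself, and the runs do not show how; it beats winter if the ratio drops under 1.01. I commit to winter, with dusk open.

The forecast gives 30.6% at 80 min, 30.6% after autumn, 30.5% after dusk, and names summer as best, with about 15 points for fresh D and roughly 3 for removing E, the reverse of my order. On warming it says: “Warming a settled mixture probably shifts little, and the direction is a guess.”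

The flask gives 30.8% at 80 min and 30.8% after autumn. Summer adds 12 points, winter 19 points, and dusk adds 33 points, reaching 63.7%.

    D ⇌ Z, settled at all times (K = 0.0855, ΔH = 0 kJ/mol)
    D → E (k = 0.0185 /s, Ea = 80.0 kJ/mol)
    E ⇌ L (K = 2.25, k = 0.00677 /s, Ea = 79.0 kJ/mol, ΔH = −62.0 kJ/mol)
    Z → L (k = 0.0582 /s, Ea = 76.0 kJ/mol)
    (constants at 5 °C)

The hold ratio belongs to E ⇌ L: without that step this flask shows 78.8% E at 80 min, not 30.8%. The flask has what the forecast's number does not, a ratio that moves with temperature: it falls from the 2.26 read in oak to 0.571 after dusk. At 30 °C the neighbour flask, same charge and time, holds 80.2% E and 19.8% L, a hold ratio of 0.247.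

The earlier runs and the new flask are simulated for an exercise.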